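**Retrosynthetic overview** (chroman-4-one numbering for the core: O1, C2–C4, C4a, C5–C8, C8a; ring A = pyranone, ring B = carbocycle, ring C = δ-lactone, ring D = cyclobutane)

- Disconnections: hydrolysis of the enol δ-lactone (last) ⇐ ligand-controlled dearomative prenylation at C8 ⇐ C8–CH2 union of a tricyclic chromanone–dihydrocoumarin phenol with the redox-active ester of a pinene-derived cyclobutaneacetic acid.
- Key bond: two donor carbons are joined by a light-driven oxidative decarboxylation. The phenolate carbon C8 and the carboxyl-bearing CH2 of the cyclobutane fragment meet as phenoxyl and primary alkyl radicals.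
- Enabling feature: C8 is the only unsubstituted carbon of ring B, between the C7 oxyanion and O1 of ring A, so the phenolate is electron donor, radical acceptor and its own regiocontrol. The CH2 is exocyclic to ring D, so its radical leaves both ring D stereocentres untouched.
- Ring order: ring B from phloroglucinol; ring C first (as a coumarin), then ring A (oxa-Michael), then saturation of ring C. Ring D is taken intact from (+)-α-pinene. Ring B is dearomatised and ring C opened at the end.

Key step: step 8

Assumption: the sense of induction of the chiral catalysts in steps 4 and 10 is assigned by analogy with the usual models; if it is reversed, the antipodal ligand is used without other change.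

**Step 1**
Reactants: 1 phloroglucinol; 2 ethyl 3-oxohexanoate
Product: 3 5,7-dihydroxy-4-propyl-2H-chromen-2-one
Conditions: CF3SO3H, 0 °C to rt
Reagents that add atoms: none
Why: Pechmann condensation on the threefold-symmetric triphenol can give only one coumarin, and the rigid unsaturated lactone fixes which oxygen carries ring C; no stereocentre is formed.

**Step 2**
Reactants: 3 5,7-dihydroxy-4-propyl-2H-chromen-2-one; 4 (2E)-2-methylbut-2-enoyl chloride
Product: 5 5,7-dihydroxy-8-[(2E)-2-methylbut-2-enoyl]-4-propyl-2H-chromen-2-one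
Conditions: AlCl3, PhNO2/1,2-dichloroethane, 0 °C to 40 °C
Reagents that add atoms: none
Why: Friedel–Crafts acylation of 5,7-dihydroxy-4-alkylcoumarins is expected to favour C8, between the 7-hydroxyl and the ring oxygen and away from the peri propyl group, and the mild temperature should keep the hydroxy-enone from cyclising; no stereocentre is formed.

**Step 3**
Reactants: 5 5,7-dihydroxy-8-[(2E)-2-methylbut-2-enoyl]-4-propyl-2H-chromen-2-one
Product: 6 (8R,9S)-5-hydroxy-8,9-dimethyl-4-propyl-8,9-dihydro-2H,10H-pyrano[2,3-f]chromene-2,10-dione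
Conditions: (−)-quinine (20 mol%), chlorobenzene, 15 °C
Reagents that add atoms: none
Why: cinchona-alkaloid-catalysed intramolecular oxa-Michael addition of the only hydroxyl next to the enone closes ring A by 6-endo-trig attack; the quinine–phenoxide ion pair should set the O–CH centre as R and kinetic protonation of the enol should give the cis (8R,9S) pair, which is kept away from strong base afterwards.

**Step 4**
Reactants: 6 (8R,9S)-5-hydroxy-8,9-dimethyl-4-propyl-8,9-dihydro-2H,10H-pyrano[2,3-f]chromene-2,10-dione
Product: 7 (4S,8R,9S)-5-hydroxy-8,9-dimethyl-4-propyl-3,4,8,9-tetrahydro-2H,10H-pyrano[2,3-f]chromene-2,10-dione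
Conditions: [Ir(cod){(S)-tBu-PHOX}]BArF (2 mol%), H2 (50 bar), CH2Cl2, rt
Reagents that add atoms: none
Why: iridium-catalysed asymmetric hydrogenation of a trisubstituted β-aryl-β-alkyl unsaturated ester (here the coumarin C3=C4 bond) should leave the aryl ketone untouched; the chiral P,N ligand controls the face of hydrogen delivery and sets the propyl-bearing centre as S, and the neutral medium should not epimerise the cis-chromanone.

**Step 5**
Reactants: 8 (1R,5R)-(+)-α-pinene
Product: 9 2-[(1S,3S)-3-acetyl-2,2-dimethylcyclobutyl]acetic acid (cis-pinonic acid)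
Conditions: RuCl3·xH2O (2 mol%), NaIO4, EtOAc/MeCN/H2O, rt
Reagents that add atoms: sodium periodate, [Na+].[O-]I(=O)(=O)=O
Why: ruthenium tetroxide oxidative cleavage of the trisubstituted alkene gives the methyl ketone and the acid; both cyclobutane stereocentres are the former bridgeheads of the pinene and stay cis and unchanged.

**Step 6**
Reactants: 9 2-[(1S,3S)-3-acetyl-2,2-dimethylcyclobutyl]acetic acid
Product: 10 2-[(1S,3R)-2,2-dimethyl-3-(prop-1-en-2-yl)cyclobutyl]acetic acid
Conditions: Ph3PCH3Br, KOtBu, THF, 0 °C to rt; then aq. HCl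
Reagents that add atoms: methyltriphenylphosphonium bromide, C[P+](c1ccccc1)(c1ccccc1)c1ccccc1.[Br-]
Why: Wittig methylenation of the methyl ketone on the carboxylate salt installs the isopropenyl group; no stereocentre is formed, and olefination at 0 °C should outrun enolisation of the ketone α-centre (the descriptor changes only through priorities).

**Step 7**
Reactants: 10 2-[(1S,3R)-2,2-dimethyl-3-(prop-1-en-2-yl)cyclobutyl]acetic acid; 11 N-hydroxyphthalimide
Product: 12 1,3-dioxoisoindolin-2-yl 2-[(1S,3R)-2,2-dimethyl-3-(prop-1-en-2-yl)cyclobutyl]acetate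
Conditions: N,N'-diisopropylcarbodiimide, DMAP (5 mol%), CH2Cl2, rt
Reagents that add atoms: none
Why: Steglich-type esterification gives the redox-active ester, whose carboxyl carbon is the traceless activator of the future CH2 radical; no stereocentre is involved.

**Step 8**
Reactants: 7 (4S,8R,9S)-5-hydroxy-8,9-dimethyl-4-propyl-3,4,8,9-tetrahydro-2H,10H-pyrano[2,3-f]chromene-2,10-dione; 12 1,3-dioxoisoindolin-2-yl 2-[(1S,3R)-2,2-dimethyl-3-(prop-1-en-2-yl)cyclobutyl]acetate
Product: 13 (4S,8R,9S)-6-{[(1S,3R)-2,2-dimethyl-3-(prop-1-en-2-yl)cyclobutyl]methyl}-5-hydroxy-8,9-dimethyl-4-propyl-3,4,8,9-tetrahydro-2H,10H-pyrano[2,3-f]chromene-2,10-dione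
Conditions: Cs2CO3 (0.3 equiv), DMA (0.5 M, degassed), 456 nm LEDs, 20 °C
Reagents that add atoms: none
Why: Proposed new method: the caesium phenolate of 7 (ring B is an electron-rich phloroglucinol whose oxyanion is conjugated to the ring A ketone) should form a visible-light-absorbing donor–acceptor complex with the phthalimide ester 12; excitation should transfer one electron to give the phenoxyl radical and, after N–O scission and loss of CO2, the primary cyclobutylmethyl radical, which couples with the phenoxyl radical (or adds to the phenolate and passes the electron on to a further molecule of 12 in a chain) at C8, after which loss of the C8 proton restores the phenolate. The closest known reaction types are the photochemical donor–acceptor C-alkylation of phenolates and enolates with alkyl radical precursors and the SRN1 C-alkylation of naphthoxides. No ring is closed and no stereocentre is formed; the two ring D centres are not at risk because the radical carbon is exocyclic. The step needs C–C coupling at C8 rather than O-alkylation or attack at C6 or C4a, which the substrate secures because C8 is the only unsubstituted carbon of ring B and the only site from which the adduct can rearomatise. It also needs capture of the cyclobutylmethyl radical before ring opening, for which the slow clock of this radical type and the high phenolate concentration are relied on.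

**Step 9**
Reactants: 14 3-methylbut-2-en-1-ol
Product: 15 tert-butyl 3-methylbut-2-en-1-yl carbonate
Conditions: Boc2O, DMAP (5 mol%), CH2Cl2, 0 °C to rt
Reagents that add atoms: di-tert-butyl dicarbonate, CC(C)(C)OC(=O)OC(=O)OC(C)(C)C
Why: DMAP-catalysed O-acylation of the primary allylic alcohol gives the carbonate that serves as a base-free prenyl donor; no stereocentre is involved.

**Step 10**
Reactants: 13 (aryl-alkylated phenol from step 8); 15 tert-butyl 3-methylbut-2-en-1-yl carbonate
Product: 16 (4S,6R,8R,9S)-6-{[(1S,3R)-2,2-dimethyl-3-(prop-1-en-2-yl)cyclobutyl]methyl}-8,9-dimethyl-6-(3-methylbut-2-en-1-yl)-4-propyl-3,4,8,9-tetrahydro-2H-pyrano[2,3-f]chromene-2,5,10(6H)-trione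
Conditions: Pd2(dba)3·CHCl3 (2.5 mol%), (R,R)-DACH-phenyl bisphosphine ligand (7.5 mol%), THF, 0 °C to rt
Reagents that add atoms: none
Why: Tsuji–Trost-type dearomative allylic alkylation: zerovalent palladium ionises 15 to a π-prenyl complex of divalent palladium and tert-butoxide, which deprotonates 13; the phenolate attacks the unsubstituted allyl terminus through C8 (C6 and C4a are ring-fusion carbons and O-prenylation is reversible), and the chiral ligand pocket differentiates the faces of the planar nucleophile so that the quaternary C8 centre is set as R under catalyst control.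

**Step 11**
Reactants: 16 (dearomatised enol lactone from step 10)
Product: 17 (3S)-3-[(2R,3S,8R)-8-{[(1S,3R)-2,2-dimethyl-3-(prop-1-en-2-yl)cyclobutyl]methyl}-5-hydroxy-2,3-dimethyl-8-(3-methylbut-2-en-1-yl)-4,7-dioxo-3,4,7,8-tetrahydro-2H-chromen-6-yl]hexanoic acid (CNP0364345.1)
Conditions: LiOH, THF/H2O, 0 °C; then 1 M HCl
Reagents that add atoms: lithium hydroxide, [Li+].[OH-]
Why: saponification of the enol δ-lactone, an acylated vinylogous acid and therefore far more electrophilic than an alkyl ester, releases the C5 enol and the carboxylic acid; no stereocentre is touched, and the delocalised trione anion should protect the base-sensitive cis C3 centre.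

**Compound list**

1 | phloroglucinol | Oc1cc(O)cc(O)c1 | starting material
2 | ethyl 3-oxohexanoate | CCCC(=O)CC(=O)OCC | starting material
3 | 5,7-dihydroxy-4-propyl-2H-chromen-2-one | CCCC1=CC(=O)Oc2cc(O)cc(O)c12 | intermediate
4 | (2E)-2-methylbut-2-enoyl chloride | C/C=C(\C)C(Cl)=O | starting material
5 | 5,7-dihydroxy-8-[(2E)-2-methylbut-2-enoyl]-4-propyl-2H-chromen-2-one | C/C=C(\C)C(=O)c1c(O)cc(O)c2c1OC(=O)C=C2CCC | intermediate
6 | (8R,9S)-5-hydroxy-8,9-dimethyl-4-propyl-8,9-dihydro-2H,10H-pyrano[2,3-f]chromene-2,10-dione | C[C@@H]1[C@H](C)C(=O)c2c(O1)cc(O)c3c2OC(=O)C=C3CCC | intermediate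
7 | (4S,8R,9S)-5-hydroxy-8,9-dimethyl-4-propyl-3,4,8,9-tetrahydro-2H,10H-pyrano[2,3-f]chromene-2,10-dione | C[C@@H]1[C@H](C)C(=O)c2c(O1)cc(O)c3c2OC(=O)C[C@@H]3CCC | intermediate
8 | (1R,5R)-(+)-α-pinene | CC1=CC[C@@H]2C[C@H]1C2(C)C | starting material
9 | 2-[(1S,3S)-3-acetyl-2,2-dimethylcyclobutyl]acetic acid | CC(=O)[C@H]1C[C@@H](CC(=O)O)C1(C)C | intermediate
10 | 2-[(1S,3R)-2,2-dimethyl-3-(prop-1-en-2-yl)cyclobutyl]acetic acid | C=C(C)[C@H]1C[C@@H](CC(=O)O)C1(C)C | intermediate
11 | N-hydroxyphthalimide | O=C1c2ccccc2C(=O)N1O | starting material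
12 | 1,3-dioxoisoindolin-2-yl 2-[(1S,3R)-2,2-dimethyl-3-(prop-1-en-2-yl)cyclobutyl]acetate | C=C(C)[C@H]1C[C@@H](CC(=O)ON2C(=O)c3ccccc3C2=O)C1(C)C | intermediate
13 | (4S,8R,9S)-6-{[(1S,3R)-2,2-dimethyl-3-(prop-1-en-2-yl)cyclobutyl]methyl}-5-hydroxy-8,9-dimethyl-4-propyl-3,4,8,9-tetrahydro-2H,10H-pyrano[2,3-f]chromene-2,10-dione | C[C@@H]1[C@H](C)C(=O)c2c(O1)c(C[C@@H]4C[C@H](C(C)=C)C4(C)C)c(O)c3c2OC(=O)C[C@@H]3CCC | intermediate
14 | 3-methylbut-2-en-1-ol | CC(C)=CCO | starting material
15 | tert-butyl 3-methylbut-2-en-1-yl carbonate | CC(C)=CCOC(=O)OC(C)(C)C | intermediate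
16 | (4S,6R,8R,9S)-6-{[(1S,3R)-2,2-dimethyl-3-(prop-1-en-2-yl)cyclobutyl]methyl}-8,9-dimethyl-6-(3-methylbut-2-en-1-yl)-4-propyl-3,4,8,9-tetrahydro-2H-pyrano[2,3-f]chromene-2,5,10(6H)-trione | C=C(C)[C@H]1C[C@@H](C[C@@]2(CC=C(C)C)C(=O)C4=C(OC(=O)C[C@@H]4CCC)C3=C2O[C@H](C)[C@H](C)C3=O)C1(C)C | intermediate
17 | (3S)-3-[(2R,3S,8R)-8-{[(1S,3R)-2,2-dimethyl-3-(prop-1-en-2-yl)cyclobutyl]methyl}-5-hydroxy-2,3-dimethyl-8-(3-methylbut-2-en-1-yl)-4,7-dioxo-3,4,7,8-tetrahydro-2H-chromen-6-yl]hexanoic acid | C=C(C)[C@H]1C[C@@H](C[C@@]2(CC=C(C)C)C(=O)C([C@@H](CCC)CC(=O)O)=C(O)C3=C2O[C@H](C)[C@H](C)C3=O)C1(C)C | target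

**Step count:** 11 steps in total. Longest linear sequence: 7 steps (steps 1, 2, 3, 4, 8, 10, 11).

**Steps most likely to fail**

1. Step 8 (proposed new method). Possible failures:
   - the cyclobutylmethyl radical may open its ring before it is captured;
   - the phenolate may be O-alkylated or may take the acyl group from the active ester;
   - the light-induced electron transfer may be inefficient.

   Fallback with known chemistry: from 7, iodination at the only free ring position (N-iodosuccinimide, CH2Cl2, 0 °C) should give (4S,8R,9S)-5-hydroxy-6-iodo-8,9-dimethyl-4-propyl-3,4,8,9-tetrahydro-2H,10H-pyrano[2,3-f]chromene-2,10-dione F1. Nickel-catalysed reductive decarboxylative cross-electrophile coupling of F1 with 12 (NiBr2(dme), 4,4'-di-tert-butyl-2,2'-bipyridine, Zn, DMA, rt) then returns to 13. Here the alkyl radical is intercepted by the nickel catalyst instead of by the arene.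

2. Step 10. Possible failures: poor or reversed facial selectivity at C8 under ligand control, and persistent O-prenylation.

   Fallback that changes the mode of stereocontrol: from 13, alkylative dearomatisation under chiral ion-pair (phase-transfer) control with 1-bromo-3-methylbut-2-ene, solid Cs2CO3 and N-(9-anthracenylmethyl)cinchoninium or -cinchonidinium bromide (10 mol%; the pseudoenantiomer that furnishes the drawn C8 configuration) in toluene at −20 °C should give 16 directly. No new compound is made (F0).

3. Step 4. Possible failures: sluggish hydrogenation of the electron-rich, peri-hindered coumarin double bond, and insufficient or reversed enantioselection.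

   Fallback that builds the stereocentre by C–C bond formation instead of reduction, starting from 1:
   - condensation with ethyl propiolate (ZnCl2, 90 °C) should give 5,7-dihydroxy-2H-chromen-2-one F2;
   - Friedel–Crafts acylation with 4 as in step 2 should give 5,7-dihydroxy-8-[(2E)-2-methylbut-2-enoyl]-2H-chromen-2-one F3;
   - quinine-catalysed oxa-Michael cyclisation as in step 3 should give (8R,9S)-5-hydroxy-8,9-dimethyl-8,9-dihydro-2H,10H-pyrano[2,3-f]chromene-2,10-dione F4;
   - rhodium-catalysed asymmetric conjugate addition of (E)-prop-1-enylboronic acid (Rh(acac)(C2H4)2, (R)-SEGPHOS, dioxane/H2O, 60 °C) should give (4R,8R,9S)-5-hydroxy-8,9-dimethyl-4-[(1E)-prop-1-en-1-yl]-3,4,8,9-tetrahydro-2H,10H-pyrano[2,3-f]chromene-2,10-dione F5;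
   - hydrogenation of the propenyl group (H2, Pd/C, EtOAc) returns to 7.

**Further compounds**

F1 | step 8 | (4S,8R,9S)-5-hydroxy-6-iodo-8,9-dimethyl-4-propyl-3,4,8,9-tetrahydro-2H,10H-pyrano[2,3-f]chromene-2,10-dione | C[C@@H]1[C@H](C)C(=O)c2c(O1)c(I)c(O)c3c2OC(=O)C[C@@H]3CCC
F0 | step 10 | none | none
F2 | step 4 | 5,7-dihydroxy-2H-chromen-2-one | O=C1C=Cc2c(O)cc(O)cc2O1
F3 | step 4 | 5,7-dihydroxy-8-[(2E)-2-methylbut-2-enoyl]-2H-chromen-2-one | C/C=C(\C)C(=O)c1c(O)cc(O)c2c1OC(=O)C=C2
F4 | step 4 | (8R,9S)-5-hydroxy-8,9-dimethyl-8,9-dihydro-2H,10H-pyrano[2,3-f]chromene-2,10-dione | C[C@@H]1[C@H](C)C(=O)c2c(O1)cc(O)c3c2OC(=O)C=C3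
F5 | step 4 | (4R,8R,9S)-5-hydroxy-8,9-dimethyl-4-[(1E)-prop-1-en-1-yl]-3,4,8,9-tetrahydro-2H,10H-pyrano[2,3-f]chromene-2,10-dione | C[C@@H]1[C@H](C)C(=O)c2c(O1)cc(O)c3c2OC(=O)C[C@@H]3/C=C/C
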